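**Retrosynthetic overview**

1. Numbering: unprimed atoms belong to the benzopyranone (rings A and C), primed atoms to the 3-aryl ring B. Unit 1 is the isoflavone joined through C3' of its ring B; unit 2 is the one joined through C8 of its ring A.
2. Enabling feature: both carbons of the biaryl bond carry an ortho phenolic oxygen (O4' on ring B of unit 1, O7 on ring A of unit 2), giving a 2,2'-biphenol array O4'–C4'–C3'–C8–C7–O7 that one silicon atom can bridge.
3. Key disconnection: C3'–C8, formed by Pd-catalysed C–H arylation inside a temporary seven-membered ring (O4'–Si(tBu)2–O7 bridge). Bromine at C8 fixes one site; the two C–H bonds ortho to O4' on ring B are equivalent.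
4. Unit 2 is 8-bromoformononetin, with ring C built on 2-bromoresorcinol so that Br sits at C8 by construction. Unit 1 is daidzein, 7-O-methylated.
5. Ring order: ring C of unit 2 (step 1), temporary dioxasilepine ring (step 4), ring opened by fluoride (step 5), then O-demethylation (step 6).

Key step: step 4

Remark on the chemistry: the SMILES carries no descriptor for the C3'–C8 axis, which has only three small ortho substituents (4'-OH, 7-OH, ring oxygen O1) and is assumed to equilibrate, so the route builds the constitution as drawn without an atroposelective step; should the atropisomers prove separable, the M form would be taken from 11 by HPLC on a chiral phase.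

**Route**

Step 1
Reactants: 1 2-bromoresorcinol; 2 4-methoxyphenylacetic acid
Product: 4 8-bromoformononetin [8-bromo-7-hydroxy-3-(4-methoxyphenyl)-4H-chromen-4-one], via deoxybenzoin 3 (not isolated)
Conditions: BF3·OEt2 (neat), 85 °C; then DMF, MsCl, 70 °C; aq. NaOAc work-up
Reagents that add atoms: N,N-dimethylformamide, CN(C)C=O
Why: BF3-mediated Friedel–Crafts acylation at C4 of the resorcinol (ortho to one OH, para to the other, the only activated type of position) should give the deoxybenzoin, whose methylene is formylated by the Vilsmeier-type reagent from DMF and MsCl and closes onto the ortho hydroxyl with loss of dimethylamine (the standard one-pot deoxybenzoin route to 7-hydroxyisoflavones), so bromine lies at C8 by construction.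

Step 2
Reactants: 5 daidzein
Product: 6 isoformononetin [3-(4-hydroxyphenyl)-7-methoxy-4H-chromen-4-one]
Conditions: MeI (1.05 equiv), K2CO3 (1.0 equiv), DMF, 25 °C
Reagents that add atoms: iodomethane, CI
Why: Williamson etherification in which one equivalent of base ionises mainly the more acidic 7-OH (a vinylogous carboxylic acid through C4=O), so methylation should occur at O7 and leave the 4'-OH free.

Step 3
Reactants: 4 8-bromoformononetin; 6 isoformononetin
Product: 8 di-tert-butyl{[8-bromo-3-(4-methoxyphenyl)-4-oxo-4H-chromen-7-yl]oxy}[4-(7-methoxy-4-oxo-4H-chromen-3-yl)phenoxy]silane, via aryloxysilyl triflate 7 (not isolated)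
Conditions: tBu2Si(OTf)2 (1.0 equiv), Et3N, CH2Cl2, −40 → 0 °C (4 added slowly); then 6, DMAP (cat.), 0 → 40 °C
Reagents that add atoms: di-tert-butylsilyl bis(trifluoromethanesulfonate), CC(C)(C)[Si](OS(=O)(=O)C(F)(F)F)(OS(=O)(=O)C(F)(F)F)C(C)(C)C
Why: Stepwise substitution at silicon, in which the acidic ortho-brominated 7-OH of 4 should displace only one triflate because a second attack by the same hindered phenoxide is slow, and the unhindered 4'-OH of 6 then displaces the remaining triflate under DMAP catalysis (the usual way to unsymmetrical di-tert-butylsilylene bis-ethers).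

Step 4
Reactants: 8 the bis(aryloxy)silane
Product: 9 silicon-bridged biaryl [4'-O,7-O-(di-tert-butylsilanediyl) derivative of 7-hydroxy-8-[2-hydroxy-5-(7-methoxy-4-oxo-4H-chromen-3-yl)phenyl]-3-(4-methoxyphenyl)-4H-chromen-4-one; seven-membered 1,3,2-dioxasilepine ring made of C3', C4', O, Si, O, C7, C8]
Conditions: Pd(OAc)2 (10 mol %), PCy3·HBF4 (20 mol %), Cs2CO3 (2 equiv), PivOH (30 mol %), p-xylene (0.02 M), 130 °C
Reagents that add atoms: none
Why: Oxidative addition of zerovalent palladium into the C8–Br bond should be followed by pivalate-assisted concerted metalation–deprotonation of the C3'–H bond of the tethered ring B, and reductive elimination from the eight-membered diarylpalladium ring forms the C3'–C8 bond. The closest known reaction type is the silicon-tethered Pd-catalysed intramolecular direct arylation of (2-bromoaryloxy)(aryloxy)di-tert-butylsilanes to dibenzo[d,f][1,3,2]dioxasilepines, an established entry to unsymmetrical 2,2'-biphenols. The one ring closed is the seven-membered dioxasilepine, closed at its biaryl bond by C–C reductive elimination. No stereocentre is formed, and the new axis stays free to equilibrate inside the flexible seven-membered ring. The step needs site selectivity only: the bromine built in from 2-bromoresorcinol fixes C8, C3' and C5' of ring B are equivalent, the short O–Si–O bridge keeps every other C–H bond (C6 and C8 of the methoxy-bearing ring A, both C2–H) out of reach, and dilution suppresses intermolecular arylation.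

Step 5
Reactants: 9 the silicon-bridged biaryl
Product: 10 7-hydroxy-8-[2-hydroxy-5-(7-methoxy-4-oxo-4H-chromen-3-yl)phenyl]-3-(4-methoxyphenyl)-4H-chromen-4-one
Conditions: HF·pyridine, THF/pyridine, 0 → 25 °C
Reagents that add atoms: none
Why: Fluoride-driven cleavage of both Si–O bonds (silylene deprotection) under non-basic conditions should free the two phenols while leaving the base-sensitive pyranone rings and the methyl ethers untouched.

Step 6
Reactants: 10 the biphenol dimethyl ether
Product: 11 (M)-bisoflavolin C [7-hydroxy-8-[2-hydroxy-5-(7-hydroxy-4-oxo-4H-chromen-3-yl)phenyl]-3-(4-hydroxyphenyl)-4H-chromen-4-one]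
Conditions: BBr3 (10 equiv), CH2Cl2, −78 → 25 °C; then ice-water
Reagents that add atoms: none
Why: Lewis acid-mediated aryl methyl ether cleavage (bromide attacks the methyl groups of the boron-complexed ethers) is the standard demethylation of methoxyisoflavones and should be tolerated by the chromone cores.

**Compound list**

1 | 2-bromoresorcinol (2-bromobenzene-1,3-diol) | Oc1cccc(O)c1Br | starting material
2 | 4-methoxyphenylacetic acid | COc1ccc(CC(=O)O)cc1 | starting material
3 | 1-(3-bromo-2,4-dihydroxyphenyl)-2-(4-methoxyphenyl)ethan-1-one | COc1ccc(CC(=O)c2ccc(O)c(Br)c2O)cc1 | intermediate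
4 | 8-bromo-7-hydroxy-3-(4-methoxyphenyl)-4H-chromen-4-one (8-bromoformononetin) | COc1ccc(-c2coc3c(Br)c(O)ccc3c2=O)cc1 | intermediate
5 | daidzein, 7-hydroxy-3-(4-hydroxyphenyl)-4H-chromen-4-one | O=c1c(-c2ccc(O)cc2)coc2cc(O)ccc12 | starting material
6 | isoformononetin, 3-(4-hydroxyphenyl)-7-methoxy-4H-chromen-4-one | COc1ccc2c(=O)c(-c3ccc(O)cc3)coc2c1 | intermediate
7 | {[8-bromo-3-(4-methoxyphenyl)-4-oxo-4H-chromen-7-yl]oxy}di-tert-butylsilyl trifluoromethanesulfonate | COc1ccc(-c2coc3c(Br)c(O[Si](C(C)(C)C)(C(C)(C)C)OS(=O)(=O)C(F)(F)F)ccc3c2=O)cc1 | intermediate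
8 | di-tert-butyl{[8-bromo-3-(4-methoxyphenyl)-4-oxo-4H-chromen-7-yl]oxy}[4-(7-methoxy-4-oxo-4H-chromen-3-yl)phenoxy]silane | COc1ccc(-c2coc3c(Br)c(O[Si](C(C)(C)C)(C(C)(C)C)Oc4ccc(-c5coc6cc(OC)ccc6c5=O)cc4)ccc3c2=O)cc1 | intermediate
9 | silicon-bridged biaryl: C3' of unit 1 bonded to C8 of unit 2, with O4' and O7 joined by Si(tBu)2 in a dibenzo-1,3,2-dioxasilepine ring; methyl ethers at O7 of unit 1 and O4' of unit 2 | COc1ccc2c(=O)c(-c3ccc4c(c3)-c3c(ccc5c(=O)c(-c6ccc(OC)cc6)coc35)O[Si](C(C)(C)C)(C(C)(C)C)O4)coc2c1 | intermediate
10 | 7-hydroxy-8-[2-hydroxy-5-(7-methoxy-4-oxo-4H-chromen-3-yl)phenyl]-3-(4-methoxyphenyl)-4H-chromen-4-one | COc1ccc2c(=O)c(-c3ccc(O)c(c3)-c3c(O)ccc4c(=O)c(-c5ccc(OC)cc5)coc34)coc2c1 | intermediate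
11 | (M)-bisoflavolin C, 7-hydroxy-8-[2-hydroxy-5-(7-hydroxy-4-oxo-4H-chromen-3-yl)phenyl]-3-(4-hydroxyphenyl)-4H-chromen-4-one (axis as in the remark) | O=c1c(-c2ccc(O)c(-c3c(O)ccc4c(=O)c(-c5ccc(O)cc5)coc34)c2)coc2cc(O)ccc12 | target

**Step count and risks**

Total step count: 6. Longest linear sequence: 5 steps (steps 1, 3, 4, 5, 6).

The three steps most likely to fail are steps 4, 3 and 1.

Step 4 (key step): the arylpalladium intermediate may be reduced at C8 (hydrodebromination), or the silicon bridge may be cleaved by carbonate at 130 °C before C–H metalation closes the ring. The fallback is an intermolecular Suzuki–Miyaura coupling at the same bond, with all four phenols carried as methyl ethers. It sets out from 6 and 4. Compound 6 is iodinated ortho to its only free phenol (NIS, TsOH cat., MeCN, 25 °C) to give 3-(4-hydroxy-3-iodophenyl)-7-methoxy-4H-chromen-4-one F1. This is O-methylated (MeI, K2CO3, DMF) to 3-(3-iodo-4-methoxyphenyl)-7-methoxy-4H-chromen-4-one F2, then borylated (B2pin2, PdCl2(dppf), KOAc, dioxane, 90 °C) to the pinacol boronate F3. Compound 4 is O-methylated (MeI, K2CO3, DMF) to 8-bromo-7-methoxy-3-(4-methoxyphenyl)-4H-chromen-4-one F4. F3 and F4 are coupled (Pd(OAc)2, SPhos, K3PO4, toluene/water, 100 °C) to the tetramethyl ether of the target F5. BBr3 (CH2Cl2, −78 → 25 °C) then cleaves all four methyl ethers, so the fallback comes back to the route at 11.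

Step 3: the second substitution at the hindered silicon may stall, or exchange of aryloxy groups at silicon may scramble the two halves into symmetrical silanes. The fallback builds the bridge through an isolable hydrosilane instead of the bis-triflate. It sets out from 4, which is silylated with di-tert-butylchlorosilane (imidazole, DMF, 25 °C) to give 8-bromo-7-[(di-tert-butylsilyl)oxy]-3-(4-methoxyphenyl)-4H-chromen-4-one F6. The Si–H bond is brominated (NBS, CH2Cl2, 0 °C) to the bromosilane F7. Without isolation, F7 is treated with 6 and imidazole (DMF, 25 → 50 °C), and the fallback comes back to the route at 8.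

Step 1: the hot Lewis acid may cause migration or loss of bromine on the electron-rich ring, or acylation of the brominated resorcinol may be sluggish. The fallback introduces bromine after the isoflavone is built. It sets out from 2, which is combined with resorcinol in place of 1 under the same one-pot conditions (BF3·OEt2, 85 °C; then DMF, MsCl, 70 °C) to give formononetin F8. Bromination with NBS (iPr2NH cat., CH2Cl2, 0 °C) is expected at C8, the ortho position with the higher enol character in 7-hydroxybenzopyranones. Any C6 isomer would be removed by crystallisation, and the fallback comes back to the route at 4.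

**Further compounds**

F1 | step 4 | 3-(4-hydroxy-3-iodophenyl)-7-methoxy-4H-chromen-4-one | COc1ccc2c(=O)c(-c3ccc(O)c(I)c3)coc2c1
F2 | step 4 | 3-(3-iodo-4-methoxyphenyl)-7-methoxy-4H-chromen-4-one | COc1ccc2c(=O)c(-c3ccc(OC)c(I)c3)coc2c1
F3 | step 4 | 7-methoxy-3-[4-methoxy-3-(4,4,5,5-tetramethyl-1,3,2-dioxaborolan-2-yl)phenyl]-4H-chromen-4-one | COc1ccc2c(=O)c(-c3ccc(OC)c(B4OC(C)(C)C(C)(C)O4)c3)coc2c1
F4 | step 4 | 8-bromo-7-methoxy-3-(4-methoxyphenyl)-4H-chromen-4-one | COc1ccc(-c2coc3c(Br)c(OC)ccc3c2=O)cc1
F5 | step 4 | 7-methoxy-8-[2-methoxy-5-(7-methoxy-4-oxo-4H-chromen-3-yl)phenyl]-3-(4-methoxyphenyl)-4H-chromen-4-one | COc1ccc2c(=O)c(-c3ccc(OC)c(c3)-c3c(OC)ccc4c(=O)c(-c5ccc(OC)cc5)coc34)coc2c1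
F6 | step 3 | 8-bromo-7-[(di-tert-butylsilyl)oxy]-3-(4-methoxyphenyl)-4H-chromen-4-one | COc1ccc(-c2coc3c(Br)c(O[SiH](C(C)(C)C)C(C)(C)C)ccc3c2=O)cc1
F7 | step 3 | 8-bromo-7-{[bromo(di-tert-butyl)silyl]oxy}-3-(4-methoxyphenyl)-4H-chromen-4-one | COc1ccc(-c2coc3c(Br)c(O[Si](Br)(C(C)(C)C)C(C)(C)C)ccc3c2=O)cc1
F8 | step 1 | formononetin, 7-hydroxy-3-(4-methoxyphenyl)-4H-chromen-4-one | COc1ccc(-c2coc3cc(O)ccc3c2=O)cc1
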